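**Plan**

- Numbering used here: benzene ring C1(OH), C2(OH), C3(Br), C4(Br), C5(CH2SO2Me), C6(Br).
- Retrosynthesis: the catechol is masked as its cyclic carbonate and taken back by two hydrogens to a cis-3a,7a-dihydrobenzodioxolone. Ring bonds C2–C3 and C6–C1 are then cut, giving vinylene carbonate (C1, C2 and both oxygens) and a thiophene 1,1-dioxide whose four ring carbons are C3–C6. The S=O, CH2–SO2Me and C–Br bonds lead back to 3-methylthiophene.
- Enabling feature: C1 and C2 are adjacent and are the only atoms of the benzene ring that carry neither bromine nor carbon. They can therefore come from a cis-dioxygenated alkene, while C3–C6 arrive as a fully substituted diene bridged by an expellable SO2.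
- Forward order: the thiophene is tribrominated, its methyl group is converted into CH2SO2Me and the ring sulfur is oxidised. The benzene ring, the only ring that is built, arises by [4+2] cycloaddition and SO2 loss and is then dehydrogenated; the carbonate ring brought in with the dienophile is opened last.
- Stereochemistry: the target is achiral. The two sp3 centres of the cycloadduct are cis through suprafacial addition to the cyclic Z-alkene, form as a racemate and vanish on aromatisation.

Key step: step 5

Remark: the bridged adduct 9 is drawn as the endo isomer (carbonate oxygens anti to the SO2 bridge); the exo isomer would give the same diene 10.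

**Route**

Step 1
Reactants: 1 3-methylthiophene
Product: 2 2,3,5-tribromo-4-methylthiophene
Conditions: Br2 (3.3 equiv), CHCl3/AcOH, 0 °C to reflux, dark
Reagents that add atoms: bromine, BrBr
Why: Electrophilic aromatic bromination of the electron-rich thiophene should fill all three free ring positions, the two α-positions first and the remaining β-position on heating.

Step 2
Reactants: 2 2,3,5-tribromo-4-methylthiophene
Product: 3 2,3,5-tribromo-4-(bromomethyl)thiophene
Conditions: NBS (1.05 equiv), AIBN (cat.), PhCF3, 85 °C
Reagents that add atoms: N-bromosuccinimide, O=C1CCC(=O)N1Br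
Why: Wohl–Ziegler radical bromination can only attack the thenylic methyl group because every ring position is blocked, and the near-stoichiometric charge of NBS should hold back the dibromide.

Step 3
Reactants: 3 2,3,5-tribromo-4-(bromomethyl)thiophene; 4 sodium methanesulfinate (MeSO2Na)
Product: 5 2,3,5-tribromo-4-[(methylsulfonyl)methyl]thiophene
Conditions: DMF, 50 °C
Reagents that add atoms: none
Why: SN2 displacement of the activated thenylic bromide by the soft sulfur end of the sulfinate should give the sulfone directly, and the ring C–Br bonds are inert to this nucleophile.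

Step 4
Reactants: 5 2,3,5-tribromo-4-[(methylsulfonyl)methyl]thiophene
Product: 7 2,3,5-tribromo-4-[(methylsulfonyl)methyl]thiophene 1,1-dioxide, via thiophene 1-oxide 6 (not isolated)
Conditions: urea·H2O2, (CF3CO)2O, CH2Cl2, 0 °C to rt
Reagents that add atoms: trifluoroperacetic acid, OOC(=O)C(F)(F)F, made in the flask from urea–hydrogen peroxide, NC(N)=O.OO, and trifluoroacetic anhydride, O=C(OC(=O)C(F)(F)F)C(F)(F)F
Why: Electrophilic S-oxidation of a perhalogenated thiophene by anhydrous trifluoroperacetic acid is the established entry to tetrahalothiophene dioxides; the non-aromatic sulfoxide 6 should be oxidised on faster than it forms, and the side-chain sulfone is already fully oxidised.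

Step 5
Reactants: 7 2,3,5-tribromo-4-[(methylsulfonyl)methyl]thiophene 1,1-dioxide; 8 vinylene carbonate (1,3-dioxol-2-one)
Product: 10 racemic cis-4,5,7-tribromo-6-[(methylsulfonyl)methyl]-3a,7a-dihydro-1,3-benzodioxol-2-one, via sulfone-bridged cycloadduct 9 (not isolated)
Conditions: 8 (5 equiv), BHT (cat.), PhMe, 105 °C, slow N2 sweep
Reagents that add atoms: none
Why: The electron-poor, non-aromatic diene of 7 and the oxygen-substituted alkene of 8 should combine in a concerted suprafacial inverse-electron-demand Diels–Alder reaction, after which the strained 7-thiabicyclo[2.2.1]heptene 7,7-dioxide 9 expels SO2 in a thermally allowed cheletropic step to leave the cyclohexa-1,3-diene. The closest known reaction type is the cycloaddition of tetrahalothiophene 1,1-dioxides to alkenes with spontaneous SO2 loss. The six-membered carbocycle closes by intermolecular [4+2] cycloaddition in which both new C–C bonds (target C2–C3 and C6–C1) form together, and the carbonate ring is carried in unchanged from 8. The two new stereocentres (C3a and C7a) are cis because the Z geometry of the cyclic alkene is transferred suprafacially, and with no chiral element present the product is racemic. No regiochemical issue arises because 8 is symmetric, and the endo or exo sense of 9 is erased with the bridge; the selectivity that matters is retention of both C–O bonds, which the neutral base-free medium, the nitrogen sweep that removes SO2 and the trans disposition of each ring-fusion hydrogen to the neighbouring oxygen (no syn elimination) should secure.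

Step 6
Reactants: 10 racemic cis-4,5,7-tribromo-6-[(methylsulfonyl)methyl]-3a,7a-dihydro-1,3-benzodioxol-2-one
Product: 11 4,5,7-tribromo-6-[(methylsulfonyl)methyl]-1,3-benzodioxol-2-one
Conditions: DDQ (1.5 equiv), PhCl, 90 °C
Reagents that add atoms: none
Why: Quinone dehydrogenation should proceed by hydride abstraction from an allylic, oxygen-bearing ring-fusion C–H to give an oxygen-stabilised cyclohexadienyl cation that loses the second ring-fusion proton, so the ring aromatises under neutral conditions with both C–O bonds intact and both stereocentres removed.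

Step 7
Reactants: 11 4,5,7-tribromo-6-[(methylsulfonyl)methyl]-1,3-benzodioxol-2-one
Product: 12 3,4,6-tribromo-5-[(methylsulfonyl)methyl]benzene-1,2-diol
Conditions: LiOH (4 equiv), THF/H2O (degassed), 0 °C; then 1 M HCl
Reagents that add atoms: none
Why: Saponification of the strained, electron-poor cyclic aryl carbonate should be fast at 0 °C with loss of CO2, and exclusion of air followed by acidification protects the catecholate from autoxidation.

**Compound list**

1 | 3-methylthiophene | Cc1ccsc1 | starting material
2 | 2,3,5-tribromo-4-methylthiophene | Cc1c(Br)sc(Br)c1Br | intermediate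
3 | 2,3,5-tribromo-4-(bromomethyl)thiophene | BrCc1c(Br)sc(Br)c1Br | intermediate
4 | sodium methanesulfinate | CS(=O)[O-].[Na+] | starting material
5 | 2,3,5-tribromo-4-[(methylsulfonyl)methyl]thiophene | CS(=O)(=O)Cc1c(Br)sc(Br)c1Br | intermediate
6 | 2,3,5-tribromo-4-[(methylsulfonyl)methyl]thiophene 1-oxide (pyramidal sulfur, racemic; formed in the flask, not isolated) | CS(=O)(=O)CC1=C(Br)S(=O)C(Br)=C1Br | intermediate
7 | 2,3,5-tribromo-4-[(methylsulfonyl)methyl]thiophene 1,1-dioxide | CS(=O)(=O)CC1=C(Br)S(=O)(=O)C(Br)=C1Br | intermediate
8 | vinylene carbonate (1,3-dioxol-2-one) | O=C1OC=CO1 | starting material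
9 | racemic endo cycloadduct, 4,5,7-tribromo-6-[(methylsulfonyl)methyl]-3a,4,7,7a-tetrahydro-4,7-epithio-1,3-benzodioxol-2-one 8,8-dioxide (carbonate oxygens cis to each other and anti to the SO2 bridge; formed in the flask, not isolated) | O=C1O[C@@H]2[C@H](O1)[C@]3(Br)C(CS(C)(=O)=O)=C(Br)[C@@]2(Br)S3(=O)=O | intermediate
10 | racemic cis-4,5,7-tribromo-6-[(methylsulfonyl)methyl]-3a,7a-dihydro-1,3-benzodioxol-2-one (3a-H and 7a-H on the same face) | O=C1O[C@H]2C(Br)=C(Br)C(CS(C)(=O)=O)=C(Br)[C@H]2O1 | intermediate
11 | 4,5,7-tribromo-6-[(methylsulfonyl)methyl]-1,3-benzodioxol-2-one | O=C1Oc2c(Br)c(Br)c(CS(C)(=O)=O)c(Br)c2O1 | intermediate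
12 | 3,4,6-tribromo-5-[(methylsulfonyl)methyl]benzene-1,2-diol | CS(=O)(=O)Cc1c(Br)c(O)c(O)c(Br)c1Br | target

**Step count and risks**

Total step count: 7. Longest linear sequence: 7 steps (from 1 to 12).

Steps most likely to fail:

1. Step 5. The cycloaddition may be too slow at temperatures the diene tolerates, because the carbonate carbonyl lowers the electron density of the alkene, so that thermal decay of the thiophene dioxide and radical polymerisation of the dienophile win. Fallback: starting again from 7, the alkene would be replaced by the far more electron-rich enol ether 2,3-dihydro-1,4-dioxine (C1COC=CO1), which should add to this class of diene at or near room temperature. The sulfone-bridged cycloadduct F1 would lose SO2 to racemic cis-5,6,8-tribromo-7-[(methylsulfonyl)methyl]-2,3,4a,8a-tetrahydro-1,4-benzodioxine F2. DDQ in PhCl would dehydrogenate this, now aided by the ether oxygens, to 5,6,8-tribromo-7-[(methylsulfonyl)methyl]-2,3-dihydro-1,4-benzodioxine F3. Excess BBr3 in CH2Cl2 would then cleave the ethylene bridge, and the route is rejoined at 12.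

2. Step 6. Hydride abstraction from the tribrominated, acyloxy-substituted diene may be sluggish, and during prolonged heating the acidic hydroquinone may trigger ionisation of an allylic C–O bond, so that one oxygen is lost and a phenol results. Fallback: from 10, the hydride transfer would be replaced by radical halogenation and elimination. NBS with catalytic AIBN in PhCF3 at 80 °C should brominate a ring-fusion C–H, the weakest C–H bond because it leads to an oxygen-substituted pentadienyl radical. The resulting racemic cis-fused ring-fusion bromide, 3a,4,5,7-tetrabromo-6-[(methylsulfonyl)methyl]-3a,7a-dihydro-1,3-benzodioxol-2-one F4, should lose HBr across the ring fusion on warming, since bromide departs far more readily than the carbonate oxygen. The route is rejoined at 11.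

3. Step 4. S-oxidation may stall on a thiophene deactivated by three bromines and the sulfonylmethyl group, and the dioxide, once formed, may tautomerise or decompose through its acidic CH2 during the long exposure needed. Fallback: from 2, the oxidation would be moved ahead of the side-chain chemistry. Trifluoroperacetic acid should take the more electron-rich methyl compound through 2,3,5-tribromo-4-methylthiophene 1-oxide F5 to 2,3,5-tribromo-4-methylthiophene 1,1-dioxide F6, which has no acidic methylene. Cycloaddition with 8 under the conditions of step 5 would pass through the sulfone-bridged cycloadduct F7 to racemic cis-4,5,7-tribromo-6-methyl-3a,7a-dihydro-1,3-benzodioxol-2-one F8, and DDQ would give 4,5,7-tribromo-6-methyl-1,3-benzodioxol-2-one F9. Wohl–Ziegler bromination (NBS, AIBN, PhCF3) would then give 4,5,7-tribromo-6-(bromomethyl)-1,3-benzodioxol-2-one F10, and displacement with 4 in dry DMF rejoins the route at 11.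

**Further compounds**

F1 | step 5 | racemic endo 5,6,8-tribromo-7-[(methylsulfonyl)methyl]-2,3,4a,5,8,8a-hexahydro-5,8-epithio-1,4-benzodioxine 9,9-dioxide | C1CO[C@@H]2[C@H](O1)[C@]3(Br)C(CS(C)(=O)=O)=C(Br)[C@@]2(Br)S3(=O)=O
F2 | step 5 | racemic cis-5,6,8-tribromo-7-[(methylsulfonyl)methyl]-2,3,4a,8a-tetrahydro-1,4-benzodioxine | C1CO[C@H]2C(Br)=C(Br)C(CS(C)(=O)=O)=C(Br)[C@H]2O1
F3 | step 5 | 5,6,8-tribromo-7-[(methylsulfonyl)methyl]-2,3-dihydro-1,4-benzodioxine | C1COc2c(Br)c(Br)c(CS(C)(=O)=O)c(Br)c2O1
F4 | step 6 | racemic cis-fused 3a,4,5,7-tetrabromo-6-[(methylsulfonyl)methyl]-3a,7a-dihydro-1,3-benzodioxol-2-one | O=C1O[C@@]2(Br)C(Br)=C(Br)C(CS(C)(=O)=O)=C(Br)[C@H]2O1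
F5 | step 4 | 2,3,5-tribromo-4-methylthiophene 1-oxide | CC1=C(Br)S(=O)C(Br)=C1Br
F6 | step 4 | 2,3,5-tribromo-4-methylthiophene 1,1-dioxide | CC1=C(Br)S(=O)(=O)C(Br)=C1Br
F7 | step 4 | racemic endo 4,5,7-tribromo-6-methyl-3a,4,7,7a-tetrahydro-4,7-epithio-1,3-benzodioxol-2-one 8,8-dioxide | O=C1O[C@@H]2[C@H](O1)[C@]3(Br)C(C)=C(Br)[C@@]2(Br)S3(=O)=O
F8 | step 4 | racemic cis-4,5,7-tribromo-6-methyl-3a,7a-dihydro-1,3-benzodioxol-2-one | O=C1O[C@H]2C(Br)=C(Br)C(C)=C(Br)[C@H]2O1
F9 | step 4 | 4,5,7-tribromo-6-methyl-1,3-benzodioxol-2-one | O=C1Oc2c(Br)c(Br)c(C)c(Br)c2O1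
F10 | step 4 | 4,5,7-tribromo-6-(bromomethyl)-1,3-benzodioxol-2-one | O=C1Oc2c(Br)c(Br)c(CBr)c(Br)c2O1
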